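**Plan**

- Retrosynthesis cuts the ring at O1–C6 and C2–C3 (an aldehyde plus a C5 silyl dienol ether). It cuts the side chain (C1′ on ring C2) at C8′–C9′ and at C10′=C11′, both of which are made in one operation.
- Enabling feature: the isolated cis-CH=CH (C10′=C11′) has on its ring side a plain CH2 (C9′) bonded to CH2 (C8′). C9′ and C10′ are therefore the β- and α-carbons of a vinylphosphonium salt, with an alkyl nucleophile on one side and an aldehyde on the other.
- Forward: a C9 alkylcuprate adds to vinyltriphenylphosphonium bromide (C8′–C9′) and the ylide so formed olefinates nonanal (C10′=C11′). The C20 chain is then taken to (Z)-icos-11-enal and the dihydropyranone ring is closed last.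
- Stereochemistry: the Z-alkene comes from the kinetic Wittig reaction of a non-stabilised ylide; C2 (R) comes from a BINOL–Ti-catalysed aldol addition. No later step touches either element.

Key step: step 2

Assumption: the (S)-BINOL–Ti(IV) catalyst is taken to deliver the enol silane to the Si face of an unbranched aliphatic aldehyde, which gives the (R)-carbinol; if the antipode is found, (R)-BINOL is used with no other change.

**Step 1**
Reactants: 1 9-bromononan-1-ol
Product: 2 [(9-bromononyl)oxy](tert-butyl)dimethylsilane
Conditions: TBSCl, imidazole, DMF, 0 °C → rt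
Reagents that add atoms: tert-butyl(chloro)dimethylsilane (TBSCl), CC(C)(C)[Si](C)(C)Cl
Why: Imidazole-promoted silyl ether formation on a primary alcohol should proceed cleanly, the primary bromide being inert to imidazole at room temperature; no stereocentre is involved.

**Step 2**
Reactants: 2 [(9-bromononyl)oxy](tert-butyl)dimethylsilane; 3 ethenyl(triphenyl)phosphonium bromide (vinyltriphenylphosphonium bromide); 4 nonanal
Product: 8 tert-butyl{[(11Z)-icos-11-en-1-yl]oxy}dimethylsilane, via Grignard reagent 5 (not isolated), via magnesium dialkylcuprate 6 (not isolated), via phosphonium ylide 7 (not isolated)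
Conditions: 2 (2.2 equiv), Mg, THF, 40 °C; CuBr·SMe2 (1.1 equiv), −40 °C; 3 (1.0 equiv), −40 → 0 °C; DMPU, then 4 (0.9 equiv), −78 °C → rt
Reagents that add atoms: none
Why: The soft dialkylcuprate 6 should add in a conjugate sense to the unsubstituted β-carbon of the vinylphosphonium cation 3, which forms the C9–C10 bond of the icosenyl chain (C8′–C9′ of the target) and gives the non-stabilised ylide 7 without any base. Ylide 7 then olefinates nonanal through a kinetically formed cis-oxaphosphetane that collapses by syn-cycloreversion to the alkene and triphenylphosphine oxide. The closest known reaction type is the conjugate addition of organocuprates to vinyltriphenylphosphonium bromide with in-situ Wittig trapping (a three-component Z-olefination). No ring of the target is closed and no stereocentre is formed; the only new stereo-element is the C11=C12 double bond, whose Z geometry is controlled by the early, puckered [2+2] transition state of a β-unbranched non-stabilised ylide with an unbranched aldehyde at −78 °C, with DMPU keeping the metal cations from equilibrating the oxaphosphetane. The step needs β-regioselectivity (attack at carbon, not phosphorus) and chemoselectivity (no organometallic may meet the aldehyde): the cationic terminal vinyl acceptor secures the first, and adding the aldehyde only after 3 is consumed secures the second, since residual alkylcopper is inert to aldehydes at −78 °C and the silyl ether is inert throughout.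

**Step 3**
Reactants: 8 tert-butyl{[(11Z)-icos-11-en-1-yl]oxy}dimethylsilane
Product: 9 (11Z)-icos-11-en-1-ol
Conditions: CSA (10 mol%), MeOH/CH2Cl2, 0 °C → rt
Reagents that add atoms: none
Why: Acid-catalysed methanolysis of a primary TBS ether is fast under these conditions, and catalytic CSA in methanol should neither protonate nor isomerise the isolated Z-alkene.

**Step 4**
Reactants: 9 (11Z)-icos-11-en-1-ol
Product: 10 (11Z)-icos-11-enal
Conditions: TEMPO (10 mol%), PhI(OAc)2, CH2Cl2, rt
Reagents that add atoms: none
Why: The TEMPO/PhI(OAc)2 (oxoammonium) oxidation of a primary alcohol should stop at the aldehyde and leaves a Z-alkene untouched and unisomerised; the aldehyde is used at once in step 6.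

**Step 5**
Reactants: 11 (3E)-4-methoxypent-3-en-2-one
Product: 12 trimethyl{[(3E)-4-methoxypenta-1,3-dien-2-yl]oxy}silane
Conditions: LDA (commercial solution), THF, −78 °C; TMSCl, −78 → 0 °C
Reagents that add atoms: chlorotrimethylsilane (TMSCl), C[Si](C)(C)Cl
Why: Kinetic deprotonation of the acetyl methyl (α′ position) of the vinylogous ester and O-silylation of the enolate (silyl enol ether formation) should give the Danishefsky-type 2-silyloxy diene, with the C3=C4 geometry carried over unchanged.

**Step 6**
Reactants: 10 (11Z)-icos-11-enal; 12 trimethyl{[(3E)-4-methoxypenta-1,3-dien-2-yl]oxy}silane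
Product: 14 (2R)-6-methyl-2-[(10Z)-nonadec-10-en-1-yl]-2,3-dihydro-4H-pyran-4-one, via silyl aldol adduct 13 (not isolated)
Conditions: (S)-BINOL (20 mol%), Ti(OiPr)4 (10 mol%), 4 Å MS, Et2O, −20 °C; then TFA, CH2Cl2, 0 °C → rt
Reagents that add atoms: none
Why: This is a catalytic enantioselective Mukaiyama aldol addition (formal hetero-Diels–Alder reaction of a Danishefsky-type diene) in which the chiral BINOL–Ti(IV) Lewis acid shields one face of the aldehyde so that the enol silane terminus forms C2–C3 on the Si face and sets C2 as R, followed by TFA-promoted 6-endo-trig oxa-Michael addition of the C2 oxygen to the β-methoxy enone and loss of methanol, which closes O1–C6 without breaking any bond at the stereocentre.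

**Compound list**

1 | 9-bromononan-1-ol | OCCCCCCCCCBr | starting material
2 | [(9-bromononyl)oxy](tert-butyl)dimethylsilane | CC(C)(C)[Si](C)(C)OCCCCCCCCCBr | intermediate
3 | ethenyl(triphenyl)phosphonium bromide | C=C[P+](c1ccccc1)(c2ccccc2)c3ccccc3.[Br-] | starting material
4 | nonanal | CCCCCCCCC=O | starting material
5 | {9-[(tert-butyldimethylsilyl)oxy]nonyl}magnesium bromide | CC(C)(C)[Si](C)(C)OCCCCCCCCC[Mg]Br | intermediate
6 | bromomagnesium bis{9-[(tert-butyldimethylsilyl)oxy]nonyl}cuprate(I) | CC(C)(C)[Si](C)(C)OCCCCCCCCC[Cu-]CCCCCCCCCO[Si](C)(C)C(C)(C)C.[Mg+]Br | intermediate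
7 | {11-[(tert-butyldimethylsilyl)oxy]undecylidene}triphenyl-λ5-phosphane | CC(C)(C)[Si](C)(C)OCCCCCCCCCCC=P(c1ccccc1)(c2ccccc2)c3ccccc3 | intermediate
8 | tert-butyl{[(11Z)-icos-11-en-1-yl]oxy}dimethylsilane | CCCCCCCC/C=C\CCCCCCCCCCO[Si](C)(C)C(C)(C)C | intermediate
9 | (11Z)-icos-11-en-1-ol | CCCCCCCC/C=C\CCCCCCCCCCO | intermediate
10 | (11Z)-icos-11-enal | CCCCCCCC/C=C\CCCCCCCCCC=O | intermediate
11 | (3E)-4-methoxypent-3-en-2-one | CC(=O)/C=C(\C)OC | starting material
12 | trimethyl{[(3E)-4-methoxypenta-1,3-dien-2-yl]oxy}silane | C=C(O[Si](C)(C)C)/C=C(\C)OC | intermediate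
13 | (2E,6R,16Z)-2-methoxy-6-[(trimethylsilyl)oxy]pentacosa-2,16-dien-4-one | CCCCCCCC/C=C\CCCCCCCCC[C@@H](O[Si](C)(C)C)CC(=O)/C=C(\C)OC | intermediate
14 | (2R)-6-methyl-2-[(10Z)-nonadec-10-en-1-yl]-2,3-dihydro-4H-pyran-4-one | CCCCCCCC/C=C\CCCCCCCCC[C@@H]1CC(=O)C=C(C)O1 | target

**Step count and risks**

Total steps: 6. Longest linear sequence: 5 (steps 1, 2, 3, 4 and 6); step 5 makes the diene in a side branch.

Steps most likely to fail:

1. Step 2. The ylide may add to unreacted vinylphosphonium salt (oligomerisation), transfer from the cuprate may be incomplete, and salt-induced equilibration of the oxaphosphetane may erode the Z-selectivity.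
 Fallback, from 2 back to 8: displacement of the bromide of 2 with sodium benzenesulfinate (DMF, 60 °C) should give the sulfone tert-butyldimethyl{[9-(phenylsulfonyl)nonyl]oxy}silane F1. In parallel, commercial undec-2-yn-1-ol would be semihydrogenated (H2, Lindlar catalyst, quinoline) to (2Z)-undec-2-en-1-ol F2 and brominated (CBr4, PPh3, CH2Cl2, 0 °C) to (2Z)-1-bromoundec-2-ene F3. Lithiation of F1 (n-BuLi, THF, −78 °C) and SN2 alkylation with F3 would form the same C9–C10 bond with the Z-alkene already in place, giving tert-butyldimethyl{[(11Z)-9-(phenylsulfonyl)icos-11-en-1-yl]oxy}silane F4. Reductive desulfonylation of this non-allylic sulfone (6% Na/Hg, Na2HPO4, MeOH–THF, −20 °C) returns to the route at 8.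

2. Step 6. Facial discrimination may be poor with an unbranched long-chain aldehyde, and acid-induced β-elimination of the aldol may compete with ring closure.
 Fallback, from 10 back to 14: Roskamp homologation of 10 (ethyl diazoacetate, SnCl2 cat., CH2Cl2) should give ethyl (13Z)-3-oxodocos-13-enoate F5. Noyori hydrogenation with RuCl2[(R)-BINAP] (H2 at low pressure, EtOH, so that the isolated alkene is left alone) would set the carbinol, giving ethyl (3R,13Z)-3-hydroxydocos-13-enoate F6; (R)-BINAP is the ligand that gives (R)-3-hydroxy esters from 3-oxo esters. Aminolysis (MeNHOMe·HCl, i-PrMgCl, THF, −20 °C) would give (3R,13Z)-3-hydroxy-N-methoxy-N-methyldocos-13-enamide F7, and excess prop-1-ynylmagnesium bromide (THF, 0 °C) would give (6R,16Z)-6-hydroxypentacos-16-en-2-yn-4-one F8. Gold-catalysed 6-endo-dig oxycyclisation (Ph3PAuCl/AgOTf cat., CH2Cl2, rt) closes O1–C6 and arrives at 14.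

3. Step 5. Deprotonation may compete at the C5 methyl (vinylogous enolisation), and the labile silyl dienol ether may hydrolyse during isolation.
 Fallback, from 10 back to 14: pentane-2,4-dione would be bis-silylated (TMSOTf, Et3N, Et2O, 0 °C) to (3Z)-2,4-bis[(trimethylsilyl)oxy]penta-1,3-diene F9, which replaces 12 as the C5 partner of aldehyde 10 under the same BINOL–Ti catalysis. Desilylation on work-up should give (6R,16Z)-6-hydroxypentacos-16-ene-2,4-dione F10. Acid-catalysed cyclodehydration of this δ-hydroxy-β-diketone (TFA, CH2Cl2, rt; hemiketalisation at C2 of the dione, then loss of water) closes the ring and arrives at 14.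

**Further compounds**

F1 | step 2 | tert-butyldimethyl{[9-(phenylsulfonyl)nonyl]oxy}silane | CC(C)(C)[Si](C)(C)OCCCCCCCCCS(=O)(=O)c1ccccc1
F2 | step 2 | (2Z)-undec-2-en-1-ol | CCCCCCCC/C=C\CO
F3 | step 2 | (2Z)-1-bromoundec-2-ene | CCCCCCCC/C=C\CBr
F4 | step 2 | tert-butyldimethyl{[(11Z)-9-(phenylsulfonyl)icos-11-en-1-yl]oxy}silane | CCCCCCCC/C=C\CC(CCCCCCCCO[Si](C)(C)C(C)(C)C)S(=O)(=O)c1ccccc1
F5 | step 6 | ethyl (13Z)-3-oxodocos-13-enoate | CCCCCCCC/C=C\CCCCCCCCCC(=O)CC(=O)OCC
F6 | step 6 | ethyl (3R,13Z)-3-hydroxydocos-13-enoate | CCCCCCCC/C=C\CCCCCCCCC[C@@H](O)CC(=O)OCC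
F7 | step 6 | (3R,13Z)-3-hydroxy-N-methoxy-N-methyldocos-13-enamide | CCCCCCCC/C=C\CCCCCCCCC[C@@H](O)CC(=O)N(C)OC
F8 | step 6 | (6R,16Z)-6-hydroxypentacos-16-en-2-yn-4-one | CCCCCCCC/C=C\CCCCCCCCC[C@@H](O)CC(=O)C#CC
F9 | step 5 | (3Z)-2,4-bis[(trimethylsilyl)oxy]penta-1,3-diene | C=C(O[Si](C)(C)C)/C=C(/C)O[Si](C)(C)C
F10 | step 5 | (6R,16Z)-6-hydroxypentacos-16-ene-2,4-dione | CCCCCCCC/C=C\CCCCCCCCC[C@@H](O)CC(=O)CC(C)=O
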